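**Plan**

- Retrosynthesis cuts three bonds in this order: the N–C bond from the 2-amino nitrogen to C4 of the 1-methylimidazole-2,5-dione ring, the imidazole C4–CH2 bond to the 4-methoxybenzyl group, and the imidazole C5–CH2 bond to the 3-hydroxy-4,5-dimethoxybenzyl group.
- Enabling feature: N1-methyl, C2 with its amino nitrogen, N3, C4 and C5 of the target's imidazole are the ring atoms of creatinine in the same sequence. The one acidic C–H position of creatinine is the C5 methylene between N1 and the C4 carbonyl, which is the carbon that must carry the trioxygenated benzyl group.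
- Forward order: neither ring is built. The creatinine ring is benzylated at C5 (condensation, hydrogenation), aromatised by enol triflation of the C4 carbonyl, benzylated at C4 by Negishi coupling, unmasked, and joined to intact 1-methylparabanic acid.
- Stereochemistry: the target has none. The alkene geometry of 3 and the racemic C5 centre of 4 to 6 are transient and disappear in steps 2 and 5.

Key step: step 1

Assumption: 3 is drawn as the E isomer (aryl group remote from N-methyl); the geometry has no bearing on the route because step 2 saturates the alkene.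

**Route**

Step 1
Reactants: 1 creatinine; 2 3-hydroxy-4,5-dimethoxybenzaldehyde
Product: 3 (E)-2-amino-5-(3-hydroxy-4,5-dimethoxybenzylidene)-1-methyl-1,5-dihydro-4H-imidazol-4-one
Conditions: NaOAc, AcOH, reflux
Reagents that add atoms: none
Why: Acetate reversibly enolises C5 of 1, the only C–H acidic ring position because it lies between N1 and the C4 carbonyl, the enol adds to the aldehyde of 2, and loss of water from the aldol gives the conjugated arylidene, so that the C5–benzylic carbon bond is the one skeletal bond formed. The closest known reaction type is the Knoevenagel condensation of creatinine and of hydantoins with aromatic aldehydes in buffered acetic acid. No ring is closed and no stereocentre is created; the alkene geometry, expected to be E under thermodynamic control, is removed in step 2. The step needs condensation at C5 in preference to imine formation at the 2-amino group, and this is secured because that nitrogen belongs to a delocalised acylguanidine that is a poor nucleophile in acetic acid and any hemiaminal formed there reverts, whereas dehydration at C5 is irreversible. The free phenol of 2 is a spectator in this weakly acidic medium. The outcome places the trioxygenated benzyl carbon on the ring carbon next to N-methyl, which settles the regiochemical question of the target.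

Step 2
Reactants: 3 (E)-2-amino-5-(3-hydroxy-4,5-dimethoxybenzylidene)-1-methyl-1,5-dihydro-4H-imidazol-4-one
Product: 4 (±)-2-amino-5-(3-hydroxy-4,5-dimethoxybenzyl)-1-methyl-1,5-dihydro-4H-imidazol-4-one
Conditions: H2 (1 atm), Pd/C (10 wt%), MeOH–AcOH, 25 °C
Reagents that add atoms: none
Why: Heterogeneous catalytic hydrogenation of the polarised exocyclic alkene is expected to be fast and leaves the aryl ethers and the acylguanidine untouched, and the C5 stereocentre it creates forms as a racemate that needs no control because step 5 removes it.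

Step 3
Reactants: 4 (±)-2-amino-5-(3-hydroxy-4,5-dimethoxybenzyl)-1-methyl-1,5-dihydro-4H-imidazol-4-one
Product: 5 (±)-2-amino-5-[3-(tert-butyldimethylsilyloxy)-4,5-dimethoxybenzyl]-1-methyl-1,5-dihydro-4H-imidazol-4-one
Conditions: TBSCl, imidazole, DMF, 25 °C
Reagents that add atoms: tert-butyldimethylsilyl chloride (TBSCl), CC(C)(C)[Si](C)(C)Cl
Why: Imidazole-promoted silylation (silyl ether protection) is selective for the phenol because any silyl group taken up by the acylguanidine nitrogen is lost on aqueous work-up, and the ether also makes the polar creatinine derivative soluble in organic solvents.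

Step 4
Reactants: 5 (±)-2-amino-5-[3-(tert-butyldimethylsilyloxy)-4,5-dimethoxybenzyl]-1-methyl-1,5-dihydro-4H-imidazol-4-one
Product: 6 (±)-(E)-N'-{5-[3-(tert-butyldimethylsilyloxy)-4,5-dimethoxybenzyl]-1-methyl-4-oxo-4,5-dihydro-1H-imidazol-2-yl}-N,N-dimethylformimidamide
Conditions: Me2NCH(OMe)2, DMF, 25 °C
Reagents that add atoms: N,N-dimethylformamide dimethyl acetal, COC(OC)N(C)C
Why: Condensation of the primary amino group with the amide acetal (N,N-dimethylformamidine protection, as used for the exocyclic amine of guanine-type acylguanidines) removes both N–H bonds so that C5–H is the only acidic site left, the E amidine being the expected thermodynamic isomer and room temperature keeping the acetal from acting as a methylating agent.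

Step 5
Reactants: 6 (±)-(E)-N'-{5-[3-(tert-butyldimethylsilyloxy)-4,5-dimethoxybenzyl]-1-methyl-4-oxo-4,5-dihydro-1H-imidazol-2-yl}-N,N-dimethylformimidamide
Product: 8 5-[3-(tert-butyldimethylsilyloxy)-4,5-dimethoxybenzyl]-2-{[(E)-(dimethylamino)methylene]amino}-1-methyl-1H-imidazol-4-yl trifluoromethanesulfonate, via potassium imidazol-4-olate 7 (not isolated)
Conditions: KN(SiMe3)2, THF, −78 °C; then PhNTf2, −78 → 0 °C
Reagents that add atoms: N-phenylbis(trifluoromethanesulfonimide) (PhNTf2), O=S(=O)(N(c1ccccc1)S(=O)(=O)C(F)(F)F)C(F)(F)F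
Why: Deprotonation of C5 gives an aromatic imidazol-4-olate whose hard oxygen terminus is sulfonylated by the mild triflyl donor (enol triflation of an azolone, as practised on pyrazolones and oxazol-4(5H)-ones), which aromatises the ring, erases the C5 stereocentre and turns the former carbonyl carbon into a cross-coupling site.

Step 6
Reactants: 8 5-[3-(tert-butyldimethylsilyloxy)-4,5-dimethoxybenzyl]-2-{[(E)-(dimethylamino)methylene]amino}-1-methyl-1H-imidazol-4-yl trifluoromethanesulfonate; 9 4-methoxybenzyl chloride
Product: 11 (E)-N'-{5-[3-(tert-butyldimethylsilyloxy)-4,5-dimethoxybenzyl]-4-(4-methoxybenzyl)-1-methyl-1H-imidazol-2-yl}-N,N-dimethylformimidamide, via (4-methoxybenzyl)zinc chloride 10 (not isolated)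
Conditions: 9, Zn dust, LiCl, THF, 25 °C; then 8, Pd(OAc)2 (2 mol%), SPhos (4 mol%), THF, 25 → 50 °C
Reagents that add atoms: none
Why: Negishi cross-coupling, in which LiCl-assisted zinc insertion gives the benzylic zinc chloride, zerovalent palladium carrying the electron-rich biarylphosphine inserts into the heteroaryl C–O triflate bond, and transmetalation followed by reductive elimination forms the C4–CH2 bond with no β-hydride pathway open to a benzyl group.

Step 7
Reactants: 11 (E)-N'-{5-[3-(tert-butyldimethylsilyloxy)-4,5-dimethoxybenzyl]-4-(4-methoxybenzyl)-1-methyl-1H-imidazol-2-yl}-N,N-dimethylformimidamide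
Product: 13 2-amino-5-(3-hydroxy-4,5-dimethoxybenzyl)-4-(4-methoxybenzyl)-1-methyl-1H-imidazole, via silyl-protected 2-aminoimidazole 12 (not isolated)
Conditions: N2H4·H2O, EtOH, 70 °C; then K2CO3, MeOH, 25 °C (under argon)
Reagents that add atoms: none
Why: Hydrazinolysis (transamination of the formamidine) frees the 2-amino group and carbonate-mediated methanolysis then cleaves the phenolic silyl ether, conditions to which the methyl ethers, the benzylic positions and the imidazole are inert.

Step 8
Reactants: 13 2-amino-5-(3-hydroxy-4,5-dimethoxybenzyl)-4-(4-methoxybenzyl)-1-methyl-1H-imidazole; 14 1-methylparabanic acid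
Product: 17 4-{[5-(3-hydroxy-4,5-dimethoxybenzyl)-4-(4-methoxybenzyl)-1-methyl-1H-imidazol-2-yl]amino}-1-methyl-1H-imidazole-2,5-dione, via O-silylated 1-methylparabanic acid 15 (not isolated), via trimethylsilyl ether of the target 16 (not isolated)
Conditions: 14, MeC(OSiMe3)=NSiMe3 (BSA, 3 equiv), MeCN, 80 °C; then 13, toluene, 110 °C; MeOH work-up
Reagents that add atoms: none
Why: Silyl-mediated dehydrative condensation: BSA converts the N3–H/C4=O imide unit of 14 into a silyl imidate that undergoes addition–elimination with the exocyclic amine, a reaction known for 1-methyl-2-aminoimidazoles, the carbonyl flanked by N–H being the only one that can be activated so that N-methyl ends between the two carbonyls, and methanol removes the transient phenol silyl ether.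

**Compound list**

1 | creatinine | CN1CC(=O)N=C1N | starting material
2 | 3-hydroxy-4,5-dimethoxybenzaldehyde | COc1cc(C=O)cc(O)c1OC | starting material
3 | (E)-2-amino-5-(3-hydroxy-4,5-dimethoxybenzylidene)-1-methyl-1,5-dihydro-4H-imidazol-4-one | CN1C(N)=NC(=O)/C1=C\c1cc(O)c(OC)c(OC)c1 | intermediate
4 | (±)-2-amino-5-(3-hydroxy-4,5-dimethoxybenzyl)-1-methyl-1,5-dihydro-4H-imidazol-4-one (racemic) | CN1C(N)=NC(=O)C1Cc1cc(O)c(OC)c(OC)c1 | intermediate
5 | (±)-2-amino-5-[3-(tert-butyldimethylsilyloxy)-4,5-dimethoxybenzyl]-1-methyl-1,5-dihydro-4H-imidazol-4-one (racemic) | CN1C(N)=NC(=O)C1Cc1cc(O[Si](C)(C)C(C)(C)C)c(OC)c(OC)c1 | intermediate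
6 | (±)-(E)-N'-{5-[3-(tert-butyldimethylsilyloxy)-4,5-dimethoxybenzyl]-1-methyl-4-oxo-4,5-dihydro-1H-imidazol-2-yl}-N,N-dimethylformimidamide (racemic) | CN(C)/C=N/C1=NC(=O)C(Cc2cc(O[Si](C)(C)C(C)(C)C)c(OC)c(OC)c2)N1C | intermediate
7 | potassium 5-[3-(tert-butyldimethylsilyloxy)-4,5-dimethoxybenzyl]-2-{[(E)-(dimethylamino)methylene]amino}-1-methyl-1H-imidazol-4-olate (not isolated) | [K+].CN(C)/C=N/c1nc([O-])c(Cc2cc(O[Si](C)(C)C(C)(C)C)c(OC)c(OC)c2)n1C | intermediate
8 | 5-[3-(tert-butyldimethylsilyloxy)-4,5-dimethoxybenzyl]-2-{[(E)-(dimethylamino)methylene]amino}-1-methyl-1H-imidazol-4-yl trifluoromethanesulfonate | CN(C)/C=N/c1nc(OS(=O)(=O)C(F)(F)F)c(Cc2cc(O[Si](C)(C)C(C)(C)C)c(OC)c(OC)c2)n1C | intermediate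
9 | 4-methoxybenzyl chloride | COc1ccc(CCl)cc1 | starting material
10 | (4-methoxybenzyl)zinc chloride (not isolated) | COc1ccc(C[Zn]Cl)cc1 | intermediate
11 | (E)-N'-{5-[3-(tert-butyldimethylsilyloxy)-4,5-dimethoxybenzyl]-4-(4-methoxybenzyl)-1-methyl-1H-imidazol-2-yl}-N,N-dimethylformimidamide | COc1ccc(Cc2nc(/N=C/N(C)C)n(C)c2Cc2cc(O[Si](C)(C)C(C)(C)C)c(OC)c(OC)c2)cc1 | intermediate
12 | 5-[3-(tert-butyldimethylsilyloxy)-4,5-dimethoxybenzyl]-4-(4-methoxybenzyl)-1-methyl-1H-imidazol-2-amine (not isolated) | COc1ccc(Cc2nc(N)n(C)c2Cc2cc(O[Si](C)(C)C(C)(C)C)c(OC)c(OC)c2)cc1 | intermediate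
13 | 2-amino-5-(3-hydroxy-4,5-dimethoxybenzyl)-4-(4-methoxybenzyl)-1-methyl-1H-imidazole | COc1ccc(Cc2nc(N)n(C)c2Cc2cc(O)c(OC)c(OC)c2)cc1 | intermediate
14 | 1-methylparabanic acid (1-methylimidazolidine-2,4,5-trione) | CN1C(=O)NC(=O)C1=O | starting material
15 | 1-methyl-4-(trimethylsilyloxy)-1H-imidazole-2,5-dione (not isolated) | CN1C(=O)N=C(O[Si](C)(C)C)C1=O | intermediate
16 | 4-{[5-(4,5-dimethoxy-3-(trimethylsilyloxy)benzyl)-4-(4-methoxybenzyl)-1-methyl-1H-imidazol-2-yl]amino}-1-methyl-1H-imidazole-2,5-dione (not isolated) | COc1ccc(Cc2nc(NC3=NC(=O)N(C)C3=O)n(C)c2Cc2cc(O[Si](C)(C)C)c(OC)c(OC)c2)cc1 | intermediate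
17 | 4-{[5-(3-hydroxy-4,5-dimethoxybenzyl)-4-(4-methoxybenzyl)-1-methyl-1H-imidazol-2-yl]amino}-1-methyl-1H-imidazole-2,5-dione (CNP0321799.0) | COc1ccc(Cc2nc(NC3=NC(=O)N(C)C3=O)n(C)c2Cc2cc(O)c(OC)c(OC)c2)cc1 | target

**Step count and risks**

Total step count: 8. Longest linear sequence: 8 steps (1 and 2 to 17); the zinc reagent 10 and the silyl imidate 15 are made in the flask within steps 6 and 8.

Steps most likely to fail:

Step 5 (enol triflation). The ambident imidazol-4-olate may be sulfonylated at N3 or at the amidine nitrogen instead of at oxygen, or the triflate may lose its sulfonyl group by S–O cleavage during purification and revert to 6. The fallback sets out from 6 and replaces sulfonate activation by deoxychlorination. POCl3 with i-Pr2NEt in MeCN at 70 °C, the aromatising lactam-to-chloride conversion established for imidazol-4-ones, should give (E)-N'-{4-chloro-5-[3-(tert-butyldimethylsilyloxy)-4,5-dimethoxybenzyl]-1-methyl-1H-imidazol-2-yl}-N,N-dimethylformimidamide F1. This chloride would then be coupled with the zinc reagent 10 under Pd(OAc)2 and XPhos in THF at 60 °C, and the route is rejoined at 11.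

Step 6 (Negishi coupling). Oxidative addition into the electron-rich C4–O bond may be slow, so that detriflation back to 6 and homocoupling of the benzylic zinc reagent take over. The fallback sets out from 6 and forms the same bond by polar addition to the carbonyl instead of cross-coupling. Chloride 9 is converted with Mg turnings in THF into (4-methoxybenzyl)magnesium chloride F2, which is transmetalated onto anhydrous CeCl3 at −78 °C. The weakly basic organocerium reagent should add to the C4 carbonyl of 6 without enolising C5, giving (E)-N'-{5-[3-(tert-butyldimethylsilyloxy)-4,5-dimethoxybenzyl]-4-hydroxy-4-(4-methoxybenzyl)-1-methyl-4,5-dihydro-1H-imidazol-2-yl}-N,N-dimethylformimidamide F3 as a mixture of diastereomers. Acid-promoted loss of water across C4–C5 (CF3CO2H, CH2Cl2, 25 °C) then aromatises the ring, and the route is rejoined at 11.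

Step 8 (attachment of the imidazoledione). The weakly nucleophilic exocyclic amine may react sluggishly, attack may occur through ring N3 instead, or the product ring may be opened by nucleophiles during work-up. The fallback sets out from 13 and builds the ring stepwise instead of transferring it intact.
- Amidine formation: 13 reacts with ethyl 2-ethoxy-2-iminoacetate (EtOH, catalytic AcOH, 25 °C) to give ethyl 2-amino-2-{[5-(3-hydroxy-4,5-dimethoxybenzyl)-4-(4-methoxybenzyl)-1-methyl-1H-imidazol-2-yl]imino}acetate F4.
- Carbamoylation: the unsubstituted amidine nitrogen of F4, which should outcompete the phenol, is carbamoylated with N-succinimidyl N-methylcarbamate (i-Pr2NEt, MeCN, 25 °C) to give ethyl 2-{[5-(3-hydroxy-4,5-dimethoxybenzyl)-4-(4-methoxybenzyl)-1-methyl-1H-imidazol-2-yl]amino}-2-[(methylcarbamoyl)imino]acetate F5.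
- Ring closure: the N-methyl urea nitrogen of F5 closes onto the ester (ureido-ester cyclisation as in hydantoin synthesis; Et3N, MeCN, 60 °C), and the route is rejoined at 17.

Further compounds
F1 | step 5 | (E)-N'-{4-chloro-5-[3-(tert-butyldimethylsilyloxy)-4,5-dimethoxybenzyl]-1-methyl-1H-imidazol-2-yl}-N,N-dimethylformimidamide | CN(C)/C=N/c1nc(Cl)c(Cc2cc(O[Si](C)(C)C(C)(C)C)c(OC)c(OC)c2)n1C
F2 | step 6 | (4-methoxybenzyl)magnesium chloride | COc1ccc(C[Mg]Cl)cc1
F3 | step 6 | (E)-N'-{5-[3-(tert-butyldimethylsilyloxy)-4,5-dimethoxybenzyl]-4-hydroxy-4-(4-methoxybenzyl)-1-methyl-4,5-dihydro-1H-imidazol-2-yl}-N,N-dimethylformimidamide (diastereomer mixture, racemic) | CN(C)/C=N/C1=NC(O)(Cc2ccc(OC)cc2)C(Cc2cc(O[Si](C)(C)C(C)(C)C)c(OC)c(OC)c2)N1C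
F4 | step 8 | ethyl 2-amino-2-{[5-(3-hydroxy-4,5-dimethoxybenzyl)-4-(4-methoxybenzyl)-1-methyl-1H-imidazol-2-yl]imino}acetate | CCOC(=O)C(N)=Nc1nc(Cc2ccc(OC)cc2)c(Cc2cc(O)c(OC)c(OC)c2)n1C
F5 | step 8 | ethyl 2-{[5-(3-hydroxy-4,5-dimethoxybenzyl)-4-(4-methoxybenzyl)-1-methyl-1H-imidazol-2-yl]amino}-2-[(methylcarbamoyl)imino]acetate | CCOC(=O)C(=NC(=O)NC)Nc1nc(Cc2ccc(OC)cc2)c(Cc2cc(O)c(OC)c(OC)c2)n1C
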